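**Plan**

Labels: C1 = C(CH3)(CO2Me); C2 = its CH neighbour that carries the alkene; C3=C4; C5=C6 (C6 = OCH=); O7; C8 = acetal CH; C9, C10, C11; C14 = CH between C11 and C1; C12 = all-carbon quaternary centre; C13 = CH2 bridge. Ring A = O7/C6/C5/C12/C9/C8, ring B = C9/C10/C11/C14/C12, ring C = C1/C2/C13/C12/C14, ring D = C2/C3/C4/C5/C12/C13.
Enabling feature: ring A is the acylated enol-lactol of a 1,5-dialdehyde (C6 on C5, C8 on C9). C12 is β to C8, and C5 is α to C6 and vinylogous through C3=C4, so C5–C12 is a dienamine Michael bond.
Cuts, in order: C8–O(acyl); O7–C8 and C5–C12 (one cascade, back to a bicyclic bis-enal); C4=C5 (cross-metathesis); C9=C12 (aldol condensation, ring B); C12–O and the C4 carbonyl (Baeyer–Villiger) back to a norbornanone; C11–C10 (Wittig); C1–CH3; anhydride C–O.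
Forward: meso norbornene anhydride → desymmetrization → ring C with C1, C2, C14 fixed on the bicycle → ring B → in the last step ring D, then ring A, then acylation.
Stereochemistry: absolute sense from alkaloid-mediated methanolysis of the meso anhydride; C1 by exo methylation; C14 by exo epimerization; C2 from the norbornane bridgehead (retentive Baeyer–Villiger); C12 by the tether, C9 by ring-fusion thermodynamics and C8 by anomeric control in the cascade.

Key step: step 15

Assumption: quinine is taken as the cinchona alkaloid that gives the (2S,3R) hemiester needed here (quinidine would give the antipode), and the C8/C9 arrangement of the target is taken to be the thermodynamically preferred iridoid-type one.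

**Route**

Step 1
Reactants: 1 cis-bicyclo[2.2.1]hept-5-ene-endo-2,3-dicarboxylic anhydride (meso)
Product: 2 (1R,2S,3R,4S)-3-endo-(methoxycarbonyl)bicyclo[2.2.1]hept-5-ene-2-endo-carboxylic acid
Conditions: MeOH (3 equiv), quinine (1.1 equiv), toluene–CCl4 1:1, −55 °C; aqueous HCl work-up
Reagents that add atoms: methanol (CO)
Why: Cinchona-alkaloid-mediated desymmetrizing methanolysis of a meso anhydride should open one enantiotopic carbonyl selectively, which is the source of all absolute stereochemistry (the ester-bearing carbon becomes C1, the acid-bearing carbon C14).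

Step 2
Reactants: 2 hemiester
Product: 3 3-endo-(methoxycarbonyl)-3-exo-methylbicyclo[2.2.1]hept-5-ene-2-endo-carboxylic acid
Conditions: LiN(iPr)2 (2.3 equiv), THF, −78 → −20 °C; MeI, −78 → 0 °C
Reagents that add atoms: iodomethane (CI)
Why: Ester enolate alkylation of the hemiester dianion: the second equivalent of base removes the more acidic proton α to the ester, and iodomethane should enter from the open exo face, which sets C1 with methyl exo and ester endo.

Step 3
Reactants: 3 methylated hemiester
Product: 4 iodolactone (2-endo-carboxyl lactonized to the 6-endo oxygen; 5-exo iodide)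
Conditions: I2, KI, NaHCO3, H2O–THF, 0 → 23 °C, dark
Reagents that add atoms: iodine (II)
Why: Iodolactonization: the endo carboxylate attacks the nearer alkene carbon anti to the exo iodonium ion, so oxygen is placed on the alkene carbon next to the future C12 and the two alkene carbons become different.

Step 4
Reactants: 4 iodolactone
Product: 7 dimethyl 3-exo-methyl-6-oxobicyclo[2.2.1]heptane-2-exo-3-endo-dicarboxylate, via enol lactone 5 (not isolated), via cis keto diester 6 (not isolated)
Conditions: DBU, toluene, 110 °C; then NaOMe, MeOH, 23 → 50 °C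
Reagents that add atoms: methanol (CO)
Why: Syn-exo E2 dehydroiodination (exo iodide and the exo hydrogen on the oxygen-bearing carbon are periplanar, and the only other β-hydrogen is at a bridgehead) should give the enol lactone, whose methanolysis unmasks the ketone; NaOMe then epimerizes the ester α-carbon to the more stable exo (trans) diester, which sets C14.

Step 5
Reactants: 7 trans keto diester
Product: 8 methyl 6-endo-hydroxy-2-exo-(hydroxymethyl)-3-exo-methylbicyclo[2.2.1]heptane-3-endo-carboxylate
Conditions: LiBH4 (2.2 equiv), THF, 0 → 23 °C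
Reagents that add atoms: none
Why: Chemoselective hydride reduction: the ketone and the unhindered exo secondary ester should react, while the neopentyl endo ester on the quaternary carbon survives; the carbinol centre is oxidized again in step 6, so its configuration does not matter.

Step 6
Reactants: 8 diol
Product: 9 methyl 2-exo-formyl-3-exo-methyl-6-oxobicyclo[2.2.1]heptane-3-endo-carboxylate
Conditions: Dess–Martin periodinane, NaHCO3, CH2Cl2, 23 °C
Reagents that add atoms: none
Why: Dess–Martin oxidation of both alcohols under buffered conditions should give the keto aldehyde; the exo formyl group is the thermodynamic epimer and should not scramble.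

Step 7
Reactants: 9 keto aldehyde
Product: 10 methyl 2-exo-[(Z)-3-(1,3-dioxolan-2-yl)prop-1-enyl]-3-exo-methyl-6-oxobicyclo[2.2.1]heptane-3-endo-carboxylate
Conditions: [2-(1,3-dioxolan-2-yl)ethyl]PPh3Br, KN(SiMe3)2, THF, −78 → 0 °C
Reagents that add atoms: [2-(1,3-dioxolan-2-yl)ethyl]triphenylphosphonium bromide ([Br-].C1COC(CC[P+](c2ccccc2)(c2ccccc2)c2ccccc2)O1)
Why: Wittig olefination with a non-stabilized ylide, which should react with the aldehyde much faster than with the hindered bicyclic ketone; it adds C10, C9 and the masked C8 aldehyde, and the alkene geometry is irrelevant because step 8 removes it.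

Step 8
Reactants: 10 alkene
Product: 11 methyl 2-exo-[3-(1,3-dioxolan-2-yl)propyl]-3-exo-methyl-6-oxobicyclo[2.2.1]heptane-3-endo-carboxylate
Conditions: H2 (1 atm), Pd/C, EtOAc, 23 °C
Reagents that add atoms: none
Why: Heterogeneous catalytic hydrogenation of the disubstituted alkene should leave ketone, ester and acetal untouched.

Step 9
Reactants: 11 norbornanone
Product: 12 methyl 7-[3-(1,3-dioxolan-2-yl)propyl]-6-methyl-3-oxo-2-oxabicyclo[3.2.1]octane-6-carboxylate
Conditions: mCPBA, NaHCO3, CH2Cl2, 0 → 23 °C
Reagents that add atoms: 3-chloroperoxybenzoic acid (OOC(=O)c1cccc(Cl)c1)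
Why: Baeyer–Villiger oxidation with migration of the more substituted bridgehead carbon, with retention, should put oxygen on the future C12 and turn the ketone carbon into the C4 carbonyl of a bridged lactone; this fixes C2 relative to C1 and C14.

Step 10
Reactants: 12 lactone
Product: 13 lactol (3-hydroxy-2-oxabicyclo[3.2.1]octane; both anomers)
Conditions: iBu2AlH (1.1 equiv), CH2Cl2, −78 °C
Reagents that add atoms: none
Why: Partial reduction of a lactone to the lactol at low temperature; the hindered quaternary methyl ester should react more slowly.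

Step 11
Reactants: 13 lactol
Product: 14 methyl 2-allyl-5-[3-(1,3-dioxolan-2-yl)propyl]-4-hydroxy-1-methylcyclopentane-1-carboxylate
Conditions: Ph3PCH3Br, KOtBu, THF, 0 → 40 °C
Reagents that add atoms: methyltriphenylphosphonium bromide ([Br-].C[P+](c1ccccc1)(c1ccccc1)c1ccccc1)
Why: Wittig methylenation of the lactol through its open hydroxy aldehyde form should give the allyl group on C2 and free the C12 hydroxyl.

Step 12
Reactants: 14 cyclopentanol
Product: 15 methyl 2-allyl-5-[3-(1,3-dioxolan-2-yl)propyl]-1-methyl-4-oxocyclopentane-1-carboxylate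
Conditions: Dess–Martin periodinane, NaHCO3, CH2Cl2, 23 °C
Reagents that add atoms: none
Why: Dess–Martin oxidation of the secondary alcohol under buffered, non-epimerizing conditions should give ring C as a cyclopentanone that carries C1, C2 and C14 in their final configurations.

Step 13
Reactants: 15 cyclopentanone
Product: 17 methyl 5-allyl-3-formyl-6-methyl-1,2,4,5,6,6a-hexahydropentalene-6-carboxylate, via keto aldehyde 16 (not isolated)
Conditions: 1 M HCl, THF, 23 °C; then (PhCH2)2NH·CF3CO2H, toluene, 50 °C
Reagents that add atoms: water (O)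
Why: Acetal hydrolysis, then amine-salt-mediated intramolecular aldol condensation (the enamine of the C8 aldehyde adds 5-exo to the C12 ketone, then dehydration) should close ring B as the tetrasubstituted cyclopentene carbaldehyde; C14 should hold because the epimer with the side chain trans to ester and allyl is also the more stable one.

Step 14
Reactants: 17 allyl enal
Product: 18 methyl 3-formyl-6-methyl-5-[(E)-4-oxobut-2-enyl]-1,2,4,5,6,6a-hexahydropentalene-6-carboxylate
Conditions: (E)-but-2-enal (5 equiv), second-generation Hoveyda–Grubbs catalyst RuCl2(H2IMes)(=CH–C6H4-2-OiPr) (5 mol %), CH2Cl2, 40 °C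
Reagents that add atoms: (E)-but-2-enal (C/C=C/C=O)
Why: Olefin cross-metathesis of the terminal alkene with crotonaldehyde should give the (E)-enal; the tetrasubstituted, electron-poor ring alkene is inert to the catalyst.

Step 15
Reactants: 18 bis-enal
Product: 21 CNP0315847.1, via dialdehyde 19 (not isolated), via lactol 20 (not isolated)
Conditions: pyrrolidine (0.3 equiv), PhCO2H (0.3 equiv), CHCl3, 40 °C; then (iBuCO)2O, DMAP, Et3N, CH2Cl2, 0 °C
Reagents that add atoms: 3-methylbutanoic anhydride (CC(C)CC(=O)OC(=O)CC(C)C)
Why: Proposed new method: pyrrolidine condenses with the unhindered chain enal of 18 and γ-deprotonation at C3 gives a dienamine whose α-carbon C5 adds to C12, the β-carbon of the ring B enal, after which hydrolysis gives dialdehyde 19, enolization of the doubly activated C5–H gives the C6 dienol conjugated with C3=C4, and its oxygen adds to the C8 aldehyde to give lactol 20, which the anhydride then acylates. The closest known reaction types are the amine-catalysed intramolecular Michael addition of a formyl enal with in-flask lactol acylation used for iridoid cores and the dienamine-mediated Rauhut–Currier-type cyclization of tethered bis-enals; neither has been shown with a tetrasubstituted enal acceptor that must become a quaternary carbon, but the closure is intramolecular, the adduct is removed by lactolization and acylation, and no competing ring size is available. Ring D closes by a 6-(enolexo)-exo-trig Michael addition and ring A by 6-exo-trig addition of the dienol oxygen to the C8 carbonyl (hemiacetalization). C12 is controlled by the tether, since the C2 side chain can reach C12 only on its own face of ring C, which gives the cis-bridged bicyclo[3.2.1]octene; C9 is epimerizable through the C8 enamine and should drain to the epimer with C8 cis to C5, the only one that can close a cis-fused ring A; C8 should follow the anomeric preference of the equilibrating lactol for the pseudoaxial oxygen trans to C10 (the arrangement of iridoid aglycones) and is fixed on acylation. The step needs α- and not γ-attack of the dienamine (γ-attack would close a four-membered ring), a clear donor and acceptor (the ring B enal cannot form a nucleophile at its fully substituted α-carbon and condenses only slowly with the amine) and the C5=C6 and not the C8=C9 enol ether (secured by conjugation with C3=C4 and by the greater acidity of C5–H).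

**Compound list**

1 | cis-bicyclo[2.2.1]hept-5-ene-endo-2,3-dicarboxylic anhydride (meso) | O=C1OC(=O)[C@@H]2[C@H]1[C@@H]3C=C[C@H]2C3 | starting material
2 | (1R,2S,3R,4S)-3-endo-(methoxycarbonyl)bicyclo[2.2.1]hept-5-ene-2-endo-carboxylic acid | COC(=O)[C@@H]1[C@@H]2C=C[C@@H](C2)[C@@H]1C(O)=O | intermediate
3 | 3-endo-(methoxycarbonyl)-3-exo-methylbicyclo[2.2.1]hept-5-ene-2-endo-carboxylic acid (absolute sense as in 2) | COC(=O)[C@]1(C)[C@@H]2C=C[C@@H](C2)[C@@H]1C(O)=O | intermediate
4 | iodolactone: methyl 5-exo-iodo-3-exo-methylbicyclo[2.2.1]heptane-3-endo-carboxylate with the 2-endo carboxyl lactonized to the 6-endo oxygen | COC(=O)[C@]1(C)[C@@H]2[C@@H](I)[C@@H]3OC(=O)[C@H]1[C@@H]3C2 | intermediate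
5 | enol lactone: the lactone of 4 without iodine and with a C5=C6 double bond | COC(=O)[C@]1(C)[C@@H]2C=C3OC(=O)[C@H]1[C@@H]3C2 | intermediate (not isolated)
6 | dimethyl 3-exo-methyl-6-oxobicyclo[2.2.1]heptane-2-endo,3-endo-dicarboxylate (cis) | COC(=O)[C@]1(C)[C@@H]2CC(=O)[C@@H](C2)[C@@H]1C(=O)OC | intermediate (not isolated)
7 | dimethyl 3-exo-methyl-6-oxobicyclo[2.2.1]heptane-2-exo,3-endo-dicarboxylate (trans) | COC(=O)[C@]1(C)[C@@H]2CC(=O)[C@@H](C2)[C@H]1C(=O)OC | intermediate
8 | methyl 6-endo-hydroxy-2-exo-(hydroxymethyl)-3-exo-methylbicyclo[2.2.1]heptane-3-endo-carboxylate | COC(=O)[C@]1(C)[C@@H]2C[C@H](O)[C@@H](C2)[C@H]1CO | intermediate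
9 | methyl 2-exo-formyl-3-exo-methyl-6-oxobicyclo[2.2.1]heptane-3-endo-carboxylate | COC(=O)[C@]1(C)[C@@H]2CC(=O)[C@@H](C2)[C@H]1C=O | intermediate
10 | methyl 2-exo-[(Z)-3-(1,3-dioxolan-2-yl)prop-1-enyl]-3-exo-methyl-6-oxobicyclo[2.2.1]heptane-3-endo-carboxylate | COC(=O)[C@]1(C)[C@@H]2CC(=O)[C@@H](C2)[C@H]1/C=C\CC3OCCO3 | intermediate
11 | methyl 2-exo-[3-(1,3-dioxolan-2-yl)propyl]-3-exo-methyl-6-oxobicyclo[2.2.1]heptane-3-endo-carboxylate | COC(=O)[C@]1(C)[C@@H]2CC(=O)[C@@H](C2)[C@H]1CCCC3OCCO3 | intermediate
12 | methyl 7-[3-(1,3-dioxolan-2-yl)propyl]-6-methyl-3-oxo-2-oxabicyclo[3.2.1]octane-6-carboxylate (ester on the face of the lactone bridge; methyl and side chain on the other face) | COC(=O)[C@]1(C)[C@@H]2CC(=O)O[C@@H](C2)[C@H]1CCCC3OCCO3 | intermediate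
13 | methyl 7-[3-(1,3-dioxolan-2-yl)propyl]-3-hydroxy-6-methyl-2-oxabicyclo[3.2.1]octane-6-carboxylate (lactol, both anomers) | COC(=O)[C@]1(C)[C@@H]2CC(O)O[C@@H](C2)[C@H]1CCCC3OCCO3 | intermediate
14 | methyl 2-allyl-5-[3-(1,3-dioxolan-2-yl)propyl]-4-hydroxy-1-methylcyclopentane-1-carboxylate (ester, allyl and hydroxyl on one face; methyl and the C5 side chain on the other) | COC(=O)[C@]1(C)[C@H](CC=C)C[C@H](O)[C@H]1CCCC2OCCO2 | intermediate
15 | methyl 2-allyl-5-[3-(1,3-dioxolan-2-yl)propyl]-1-methyl-4-oxocyclopentane-1-carboxylate (same relative configuration) | COC(=O)[C@]1(C)[C@H](CC=C)CC(=O)[C@H]1CCCC2OCCO2 | intermediate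
16 | methyl 2-allyl-1-methyl-4-oxo-5-(4-oxobutyl)cyclopentane-1-carboxylate | COC(=O)[C@]1(C)[C@H](CC=C)CC(=O)[C@H]1CCCC=O | intermediate (not isolated)
17 | methyl 5-allyl-3-formyl-6-methyl-1,2,4,5,6,6a-hexahydropentalene-6-carboxylate (6a-H, ester and allyl on one face; methyl on the other) | COC(=O)[C@]1(C)[C@H](CC=C)CC2=C(C=O)CC[C@@H]12 | intermediate
18 | methyl 3-formyl-6-methyl-5-[(E)-4-oxobut-2-enyl]-1,2,4,5,6,6a-hexahydropentalene-6-carboxylate | COC(=O)[C@]1(C)[C@H](C/C=C/C=O)CC2=C(C=O)CC[C@@H]12 | intermediate
19 | tricyclic dialdehyde (rings B, C, D closed; formyl on C5, epimer mixture at C5, and on C9) | COC(=O)[C@]1(C)[C@@H]2C=CC(C=O)[C@]3(C2)[C@H](C=O)CC[C@@H]13 | intermediate (not isolated)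
20 | tetracyclic lactol (the target with OH in place of the 3-methylbutanoyloxy group on C8) | COC(=O)[C@]1(C)[C@@H]2C=CC3=CO[C@@H](O)[C@@H]4CC[C@@H]1[C@]34C2 | intermediate (not isolated)
21 | CNP0315847.1 | COC(=O)[C@]1(C)[C@@H]2C=CC3=CO[C@@H](OC(=O)CC(C)C)[C@@H]4CC[C@@H]1[C@]34C2 | target

**Totals and risks**

Total step count: 15. Longest linear sequence: 15 steps (fully linear from 1).

Steps most likely to fail:

1. Step 15 (Proposed new method). The Michael addition to the fully substituted C12 may be too slow or may revert, so that intermolecular aldol and oligomerization of the bis-enal take over. Trapping of the regioisomeric C8=C9 enol-lactol is a second possible loss. Fallback, a radical closure by known reaction types, sets out from 18. α-Iodination of the chain enal (I2, K2CO3, DMAP, THF–H2O; the ring B enal has no α-hydrogen) should give the (Z)-α-iodo enal F1. Slow addition of Bu3SnH with AIBN (benzene, 80 °C) generates the C5 vinyl radical, whose 6-exo cyclization onto C12 should give the conjugated dialdehyde F2 (C4=C5, formyl on C9). Catalytic DBU then moves the double bond through the C3 dienol into lactol 20, where the route is rejoined, and acylation as in step 15 gives 21.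

2. Step 4. The syn elimination may not take place (no reaction, or attack of the base on the lactone), so that the enol lactone is never formed. Fallback, radical deiodination and separate oxidation, sets out from 4. Bu3SnH and AIBN (benzene, 80 °C) should give the iodine-free lactone F3. NaOH (aq) followed by RuCl3 (cat.) and NaIO4 on the hydroxy carboxylate should give the endo keto acid F4. MeI and K2CO3 (DMF) then give 6, where the route is rejoined; NaOMe equilibration as in step 4 leads to 7.

3. Step 5. Over-reduction of the quaternary ester, or incomplete reduction of the exo ester, would erode the differentiation of the two esters. Fallback, differentiation by saponification, sets out from 7. LiOH (1.0 equiv, THF–H2O, 0 °C) should hydrolyse only the unhindered exo ester to give the keto acid F5. BH3·SMe2 (THF, 0 → 23 °C) then reduces acid and ketone but not the ester and rejoins the route at 8.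

**Further compounds**

F1 | step 15 | methyl 3-formyl-5-[(Z)-3-iodo-4-oxobut-2-enyl]-6-methyl-1,2,4,5,6,6a-hexahydropentalene-6-carboxylate | COC(=O)[C@]1(C)[C@H](C/C=C(\I)C=O)CC2=C(C=O)CC[C@@H]12
F2 | step 15 | tricyclic conjugated dialdehyde (C4=C5 enal in ring D, formyl on C9) | COC(=O)[C@]1(C)[C@@H]2CC=C(C=O)[C@]3(C2)[C@H](C=O)CC[C@@H]13
F3 | step 4 | lactone of 4 without iodine (2-endo carboxyl lactonized to the 6-endo oxygen) | COC(=O)[C@]1(C)[C@@H]2C[C@@H]3OC(=O)[C@H]1[C@@H]3C2
F4 | step 4 | 3-endo-(methoxycarbonyl)-3-exo-methyl-6-oxobicyclo[2.2.1]heptane-2-endo-carboxylic acid | COC(=O)[C@]1(C)[C@@H]2CC(=O)[C@@H](C2)[C@@H]1C(O)=O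
F5 | step 5 | 3-endo-(methoxycarbonyl)-3-exo-methyl-6-oxobicyclo[2.2.1]heptane-2-exo-carboxylic acid | COC(=O)[C@]1(C)[C@@H]2CC(=O)[C@@H](C2)[C@H]1C(O)=O
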